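**Plan**

Numbering (labdane style): ring A = C1–C5 and C10; ring B = C5–C10; chain C11, C12; dioxane carbons C13–C16; propanoate C17, C18. The retrosynthesis cuts C11–C12 (as an olefin), then in the decalin C1–C10 and C3–C4 (ring A) back to (S)-carvone and a C3 dihalide, and in the dioxane O–C16 and O–C13.
Forward: ring B is carvone; ring A is annulated onto it in one operation; the C9 ketone becomes the C11 arm (methylenation, hydroboration, sulfone); the 1,2-dioxane aldehyde is built separately from (R)-2-methylglycidol; Julia–Kocienski union and diimide reduction finish the chain.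
Enabling feature: the two quaternary carbons of ring A, C4 and C10, flank C5. C10 is alpha to the carvone carbonyl C9 (an enolate carbon) and C4 is the internal carbon of the carvone isopropenyl group (a Markovnikov radical site), while C1–C3 are three plain CH2 groups, so a 1,3-dihalopropane can bridge them.
Stereochemistry: C5 from (S)-carvone; C10 by stereoconvergent enolate alkylation anti to the isopropenyl group; C9 by hydroboration anti to the angular methyl group; C13 from (R)-2-methylglycidol with one inversion in the perhydrolysis; C16 and C17 by tartrate-controlled crotylboration, C16 then inverted in the peroxide ring closure.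

Key step: step 2

Remark: (R)-2-methylglycidol is taken as a commercial building block, and the tartrate crotylboronate of step 12 as a reagent made by the standard procedure from (Z)-but-2-ene, triisopropyl borate and diisopropyl L-tartrate.

**Route**

Step 1
Reactants: 1 (S)-carvone
Product: 2 (5S)-2,6-dimethyl-5-(prop-1-en-2-yl)cyclohex-2-en-1-one (6-methylcarvone, both C6 epimers)
Conditions: LiN(iPr)2, THF, −78 °C; MeI, −78 → 0 °C
Reagents that add atoms: iodomethane, CI
Why: Kinetic deprotonation of the enone at the α′ carbon and enolate alkylation with iodomethane should give 2 as a mixture of C6 epimers, which does not matter because step 2 passes through the same planar enolate.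

Step 2
Reactants: 2 (5S)-2,6-dimethyl-5-(prop-1-en-2-yl)cyclohex-2-en-1-one; 3 1-chloro-3-iodopropane
Product: 6 (4aR,8aR)-2,5,5,8a-tetramethyl-4a,5,6,7,8,8a-hexahydronaphthalen-1(4H)-one, via chloropropyl ketone 4 (not isolated), via iodopropyl ketone 5 (not isolated)
Conditions: LiN(iPr)2, THF/DMPU, −78 °C, then 3, −78 → 0 °C; NaI, 50 °C; then DCE/propylene carbonate, Mn(dpm)3 (dpm = 2,2,6,6-tetramethylheptane-3,5-dionate, cat.), Ni(acac)2 (cat.), PhSiH3, K2CO3, rt
Reagents that add atoms: none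
Why: Proposed new method: the lithium enolate of 2 is planar at C10, so both C6 epimers converge, and it is C-alkylated by the iodide terminus of 3 on the face anti to the C5 isopropenyl group (the enolate alkylation known for 6-methylcarvone with primary halides), which sets C10 with the new C1–C10 bond trans to the C5–C4 bond; halide exchange then arms C3 as the iodide 5. A manganese hydride formed from Mn(dpm)3 and PhSiH3 transfers a hydrogen atom to the terminal CH2 of the isopropenyl group, the resulting tertiary C4 radical is captured by nickel that has inserted into the C3–I bond, and reductive elimination forges the C3–C4 bond, so that C4 becomes the gem-dimethyl quaternary carbon. The closest known reaction type is the manganese/nickel dual-catalytic Markovnikov hydroalkylation of 1,1-disubstituted olefins with primary alkyl iodides, which builds quaternary carbons intermolecularly; new here are its intramolecular use, the telescoping with the alkylation and the enone in the substrate. Ring A closes by a formal 6-exo-tet union of the C4 radical with C3 through a seven-membered nickelacycle, and because C4 is not stereogenic the trans ring fusion is already fixed by the alkylation, in which the C5 stereocentre of carvone controls C10. The step needs hydrogen atom transfer to the electron-rich 1,1-disubstituted alkene and not to the electron-poor trisubstituted enone, and coupling and not simple reduction of the C4 radical; the higher reactivity of the isopropenyl group toward the metal hydride and the intramolecular iodide should secure both.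

Step 3
Reactants: 6 (4aR,8aR)-2,5,5,8a-tetramethyl-4a,5,6,7,8,8a-hexahydronaphthalen-1(4H)-one
Product: 7 (4aR,8aR)-1,1,4a,6-tetramethyl-5-methylidene-1,2,3,4,4a,5,8,8a-octahydronaphthalene
Conditions: Ph3PCH3Br, KOtBu, toluene, 90 °C
Reagents that add atoms: methyltriphenylphosphonium bromide, C[P+](c1ccccc1)(c1ccccc1)c1ccccc1.[Br-]
Why: Wittig methylenation of the hindered enone carbonyl, which has no α′ hydrogen, with the small ylide under forcing conditions should give the exocyclic diene without touching the two ring-fusion stereocentres.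

Step 4
Reactants: 7 (4aR,8aR)-1,1,4a,6-tetramethyl-5-methylidene-1,2,3,4,4a,5,8,8a-octahydronaphthalene
Product: 9 [(1R,4aR,8aR)-2,5,5,8a-tetramethyl-1,4,4a,5,6,7,8,8a-octahydronaphthalen-1-yl]methanol (ent-drimenol), via alkylborane 8 (not isolated)
Conditions: 9-BBN, THF, rt → 50 °C; then NaOH, H2O2, 0 °C → rt
Reagents that add atoms: hydrogen peroxide, OO
Why: Hydroboration–oxidation: 9-BBN adds boron to the terminal carbon of the exocyclic 1,1-disubstituted alkene and delivers hydrogen to C9 from the face anti to the axial angular methyl group, so that C9 gets its hydrogen axial and the CH2OH arm equatorial and cis to the methyl group (1R), while the trisubstituted ring alkene is too hindered to react.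

Step 5
Reactants: 9 [(1R,4aR,8aR)-2,5,5,8a-tetramethyl-1,4,4a,5,6,7,8,8a-octahydronaphthalen-1-yl]methanol
Product: 10 1-phenyl-5-({[(1R,4aR,8aR)-2,5,5,8a-tetramethyl-1,4,4a,5,6,7,8,8a-octahydronaphthalen-1-yl]methyl}sulfanyl)-1H-tetrazole
Conditions: 1-phenyl-1H-tetrazole-5-thiol, PPh3, DIAD, THF, 0 °C → rt
Reagents that add atoms: 1-phenyl-1H-tetrazole-5-thiol, Sc1nnnn1-c1ccccc1
Why: Mitsunobu thioetherification of the primary alcohol with the acidic tetrazole thiol; no stereocentre is involved.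

Step 6
Reactants: 10 1-phenyl-5-({[(1R,4aR,8aR)-2,5,5,8a-tetramethyl-1,4,4a,5,6,7,8,8a-octahydronaphthalen-1-yl]methyl}sulfanyl)-1H-tetrazole
Product: 11 1-phenyl-5-({[(1R,4aR,8aR)-2,5,5,8a-tetramethyl-1,4,4a,5,6,7,8,8a-octahydronaphthalen-1-yl]methyl}sulfonyl)-1H-tetrazole
Conditions: (NH4)6Mo7O24·4H2O (cat.), 30% H2O2, EtOH, 0 °C → rt
Reagents that add atoms: hydrogen peroxide, OO
Why: Molybdate-catalysed peroxide oxidation takes the sulfide to the sulfone (sulfur oxidation) much faster than it epoxidises the hindered trisubstituted alkene.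

Step 7
Reactants: 12 [(2R)-2-methyloxiran-2-yl]methanol ((R)-2-methylglycidol)
Product: 13 (2S)-2-methylhex-5-ene-1,2-diol
Conditions: allylMgBr (3 equiv), CuI (cat.), THF, −30 → 0 °C; aq. NH4Cl
Reagents that add atoms: allylmagnesium bromide, C=CC[Mg]Br
Why: Copper-catalysed Grignard opening of the epoxide at its CH2 terminus (SN2) leaves the tertiary stereocentre untouched, the change of descriptor from R to S being only a change of priorities.

Step 8
Reactants: 13 (2S)-2-methylhex-5-ene-1,2-diol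
Product: 15 (2S)-2-(but-3-en-1-yl)-2-methyloxirane, via monotosylate 14 (not isolated)
Conditions: TsCl, Et3N, Bu2SnO (cat.), CH2Cl2, 0 °C; then K2CO3, MeOH, rt
Reagents that add atoms: none
Why: Tin-catalysed selective tosylation of the primary hydroxyl and intramolecular Williamson etherification by the tertiary alkoxide close the new epoxide with retention at the tertiary carbon.

Step 9
Reactants: 15 (2S)-2-(but-3-en-1-yl)-2-methyloxirane
Product: 16 (2R)-2-hydroperoxy-2-methylhex-5-en-1-ol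
Conditions: anhydrous H2O2 in Et2O, H3PMo12O40 (cat.), rt
Reagents that add atoms: hydrogen peroxide, OO
Why: Acid-catalysed perhydrolysis of the 2,2-disubstituted oxirane should open the ring at the tertiary carbon in a borderline SN2 fashion with inversion, turning the (S)-epoxide into the (R)-hydroperoxide.

Step 10
Reactants: 16 (2R)-2-hydroperoxy-2-methylhex-5-en-1-ol
Product: 17 tert-butyl({(2R)-2-[(tert-butyldimethylsilyl)peroxy]-2-methylhex-5-en-1-yl}oxy)dimethylsilane
Conditions: TBSCl (2.5 equiv), imidazole, DMF, 0 °C → rt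
Reagents that add atoms: tert-butyldimethylsilyl chloride, CC(C)(C)[Si](C)(C)Cl
Why: Silylation caps both the hydroperoxide and the primary alcohol (silyl peroxide and silyl ether formation) so that the peroxide survives the following carbonyl chemistry.

Step 11
Reactants: 17 tert-butyl({(2R)-2-[(tert-butyldimethylsilyl)peroxy]-2-methylhex-5-en-1-yl}oxy)dimethylsilane
Product: 19 (4R)-5-[(tert-butyldimethylsilyl)oxy]-4-[(tert-butyldimethylsilyl)peroxy]-4-methylpentanal, via ozonide 18 (not isolated)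
Conditions: O3, CH2Cl2, −78 °C; then Me2S, −78 °C → rt
Reagents that add atoms: ozone, [O-][O+]=O
Why: Ozonolysis with reductive work-up cleaves the terminal alkene to the aldehyde; silyl peroxides are inert to ozone and to Me2S at low temperature.

Step 12
Reactants: 19 (4R)-5-[(tert-butyldimethylsilyl)oxy]-4-[(tert-butyldimethylsilyl)peroxy]-4-methylpentanal
Product: 20 (3R,4R,7R)-8-[(tert-butyldimethylsilyl)oxy]-7-[(tert-butyldimethylsilyl)peroxy]-3,7-dimethyloct-1-en-4-ol
Conditions: diisopropyl (4R,5R)-2-[(2Z)-but-2-en-1-yl]-1,3,2-dioxaborolane-4,5-dicarboxylate, 4 Å molecular sieves, toluene, −78 °C; aq. NaHCO3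
Reagents that add atoms: diisopropyl (4R,5R)-2-[(2Z)-but-2-en-1-yl]-1,3,2-dioxaborolane-4,5-dicarboxylate, CC(C)OC(=O)[C@@H]1OB(C/C=C\C)O[C@H]1C(=O)OC(C)C
Why: Roush asymmetric crotylboration through a chair Zimmerman–Traxler transition state: the (Z)-crotyl geometry gives the syn pair and the (R,R)-tartrate directs attack to the si face of the aldehyde, setting (3R,4R).

Step 13
Reactants: 20 (3R,4R,7R)-8-[(tert-butyldimethylsilyl)oxy]-7-[(tert-butyldimethylsilyl)peroxy]-3,7-dimethyloct-1-en-4-ol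
Product: 21 (3R,4R,7R)-8-[(tert-butyldimethylsilyl)oxy]-7-[(tert-butyldimethylsilyl)peroxy]-3,7-dimethyloct-1-en-4-yl methanesulfonate
Conditions: MsCl, Et3N, CH2Cl2, 0 °C
Reagents that add atoms: methanesulfonyl chloride, CS(=O)(=O)Cl
Why: Mesylation of the secondary alcohol with retention turns C4 of the chain (the later ring carbon C16) into the electrophile for ring closure.

Step 14
Reactants: 21 (3R,4R,7R)-8-[(tert-butyldimethylsilyl)oxy]-7-[(tert-butyldimethylsilyl)peroxy]-3,7-dimethyloct-1-en-4-yl methanesulfonate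
Product: 22 tert-butyl({(3R,6S)-6-[(2R)-but-3-en-2-yl]-3-methyl-1,2-dioxan-3-yl}methoxy)dimethylsilane
Conditions: K2CO3, MeOH, 0 °C → rt
Reagents that add atoms: none
Why: Methanolysis cleaves the silyl peroxide (far more labile than the primary silyl ether) and the peroxide anion closes the 1,2-dioxane by intramolecular SN2 alkylation (6-exo-tet) with inversion at the mesylate carbon, as known for hydroperoxide/mesylate cyclizations to 1,2-dioxanes.

Step 15
Reactants: 22 tert-butyl({(3R,6S)-6-[(2R)-but-3-en-2-yl]-3-methyl-1,2-dioxan-3-yl}methoxy)dimethylsilane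
Product: 23 (2S)-2-[(3S,6R)-6-{[(tert-butyldimethylsilyl)oxy]methyl}-6-methyl-1,2-dioxan-3-yl]propanoic acid
Conditions: RuCl3·xH2O (cat.), NaIO4, CCl4/MeCN/H2O, rt
Reagents that add atoms: sodium periodate, [Na+].[O-]I(=O)(=O)=O; water, O
Why: Ruthenium tetroxide cleavage (Sharpless conditions) degrades the vinyl group to the carboxylic acid under non-basic conditions, so the adjacent stereocentre and the dialkyl peroxide should stay intact.

Step 16
Reactants: 23 (2S)-2-[(3S,6R)-6-{[(tert-butyldimethylsilyl)oxy]methyl}-6-methyl-1,2-dioxan-3-yl]propanoic acid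
Product: 24 methyl (2S)-2-[(3S,6R)-6-(hydroxymethyl)-6-methyl-1,2-dioxan-3-yl]propanoate
Conditions: HCl (1.25 M in MeOH), rt
Reagents that add atoms: methanol, CO
Why: Fischer esterification and acid methanolysis of the silyl ether occur in the same acidic methanol, which dialkyl peroxides tolerate.

Step 17
Reactants: 24 methyl (2S)-2-[(3S,6R)-6-(hydroxymethyl)-6-methyl-1,2-dioxan-3-yl]propanoate
Product: 25 methyl (2S)-2-[(3S,6R)-6-formyl-6-methyl-1,2-dioxan-3-yl]propanoate
Conditions: Dess–Martin periodinane, CH2Cl2, rt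
Reagents that add atoms: none
Why: Dess–Martin oxidation gives the aldehyde, which cannot enolize because its α carbon is quaternary.

Step 18
Reactants: 11 1-phenyl-5-({[(1R,4aR,8aR)-2,5,5,8a-tetramethyl-1,4,4a,5,6,7,8,8a-octahydronaphthalen-1-yl]methyl}sulfonyl)-1H-tetrazole; 25 methyl (2S)-2-[(3S,6R)-6-formyl-6-methyl-1,2-dioxan-3-yl]propanoate
Product: 26 methyl (2S)-2-[(3S,6R)-6-methyl-6-{2-[(1R,4aR,8aR)-2,5,5,8a-tetramethyl-1,4,4a,5,6,7,8,8a-octahydronaphthalen-1-yl]ethenyl}-1,2-dioxan-3-yl]propanoate (E/Z mixture)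
Conditions: 11, KN(SiMe3)2, DME, −60 °C; then 25, −60 °C → rt; aq. NH4Cl
Reagents that add atoms: none
Why: Julia–Kocienski olefination: the potassium sulfonyl carbanion adds to the non-enolizable aldehyde and Smiles rearrangement with loss of SO2 gives the C11=C12 alkene, whose geometry is irrelevant.

Step 19
Reactants: 26 methyl (2S)-2-[(3S,6R)-6-methyl-6-{2-[(1R,4aR,8aR)-2,5,5,8a-tetramethyl-1,4,4a,5,6,7,8,8a-octahydronaphthalen-1-yl]ethenyl}-1,2-dioxan-3-yl]propanoate
Product: 27 methyl (2S)-2-[(3S,6S)-6-methyl-6-{2-[(1R,4aR,8aR)-2,5,5,8a-tetramethyl-1,4,4a,5,6,7,8,8a-octahydronaphthalen-1-yl]ethyl}-1,2-dioxan-3-yl]propanoate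
Conditions: KO2CN=NCO2K, AcOH, MeOH, 0 °C → rt
Reagents that add atoms: none
Why: Diimide reduction saturates the 1,2-disubstituted alkene selectively over the trisubstituted ring alkene and leaves the O–O bond and the ester untouched.

**Compound list**

1 | (S)-carvone | CC(=C)[C@H]1CC=C(C)C(=O)C1 | starting material
2 | (5S)-2,6-dimethyl-5-(prop-1-en-2-yl)cyclohex-2-en-1-one (both C6 epimers) | CC(=C)[C@H]1CC=C(C)C(=O)C1C | intermediate
3 | 1-chloro-3-iodopropane | ClCCCI | starting material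
4 | (5R,6R)-6-(3-chloropropyl)-2,6-dimethyl-5-(prop-1-en-2-yl)cyclohex-2-en-1-one | O=C1C(C)=CC[C@H](C(C)=C)[C@@]1(C)CCCCl | intermediate
5 | (5R,6R)-6-(3-iodopropyl)-2,6-dimethyl-5-(prop-1-en-2-yl)cyclohex-2-en-1-one | O=C1C(C)=CC[C@H](C(C)=C)[C@@]1(C)CCCI | intermediate
6 | (4aR,8aR)-2,5,5,8a-tetramethyl-4a,5,6,7,8,8a-hexahydronaphthalen-1(4H)-one | O=C1C(C)=CC[C@@H]2C(C)(C)CCC[C@@]12C | intermediate
7 | (4aR,8aR)-1,1,4a,6-tetramethyl-5-methylidene-1,2,3,4,4a,5,8,8a-octahydronaphthalene | C=C1C(C)=CC[C@@H]2C(C)(C)CCC[C@@]12C | intermediate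
8 | 9-{[(1R,4aR,8aS)-2,5,5,8a-tetramethyl-1,4,4a,5,6,7,8,8a-octahydronaphthalen-1-yl]methyl}-9-borabicyclo[3.3.1]nonane | C1CC2CCCC(C1)B2C[C@@H]1C(C)=CC[C@@H]2C(C)(C)CCC[C@@]12C | intermediate
9 | [(1R,4aR,8aR)-2,5,5,8a-tetramethyl-1,4,4a,5,6,7,8,8a-octahydronaphthalen-1-yl]methanol (ent-drimenol) | OC[C@@H]1C(C)=CC[C@@H]2C(C)(C)CCC[C@@]12C | intermediate
10 | 1-phenyl-5-({[(1R,4aR,8aR)-2,5,5,8a-tetramethyl-1,4,4a,5,6,7,8,8a-octahydronaphthalen-1-yl]methyl}sulfanyl)-1H-tetrazole | C(Sc1nnnn1-c1ccccc1)[C@@H]1C(C)=CC[C@@H]2C(C)(C)CCC[C@@]12C | intermediate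
11 | 1-phenyl-5-({[(1R,4aR,8aR)-2,5,5,8a-tetramethyl-1,4,4a,5,6,7,8,8a-octahydronaphthalen-1-yl]methyl}sulfonyl)-1H-tetrazole | O=S(=O)(C[C@@H]1C(C)=CC[C@@H]2C(C)(C)CCC[C@@]12C)c1nnnn1-c1ccccc1 | intermediate
12 | [(2R)-2-methyloxiran-2-yl]methanol | OC[C@]1(C)CO1 | starting material
13 | (2S)-2-methylhex-5-ene-1,2-diol | C=CCC[C@](C)(O)CO | intermediate
14 | (2S)-2-hydroxy-2-methylhex-5-en-1-yl 4-methylbenzenesulfonate | C=CCC[C@](C)(O)COS(=O)(=O)c1ccc(C)cc1 | intermediate
15 | (2S)-2-(but-3-en-1-yl)-2-methyloxirane | C=CCC[C@@]1(C)CO1 | intermediate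
16 | (2R)-2-hydroperoxy-2-methylhex-5-en-1-ol | C=CCC[C@](C)(CO)OO | intermediate
17 | tert-butyl({(2R)-2-[(tert-butyldimethylsilyl)peroxy]-2-methylhex-5-en-1-yl}oxy)dimethylsilane | C=CCC[C@](C)(CO[Si](C)(C)C(C)(C)C)OO[Si](C)(C)C(C)(C)C | intermediate
18 | 1,2,4-trioxolane (secondary ozonide) of 17 | O1OC(CC[C@](C)(CO[Si](C)(C)C(C)(C)C)OO[Si](C)(C)C(C)(C)C)OC1 | intermediate
19 | (4R)-5-[(tert-butyldimethylsilyl)oxy]-4-[(tert-butyldimethylsilyl)peroxy]-4-methylpentanal | O=CCC[C@](C)(CO[Si](C)(C)C(C)(C)C)OO[Si](C)(C)C(C)(C)C | intermediate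
20 | (3R,4R,7R)-8-[(tert-butyldimethylsilyl)oxy]-7-[(tert-butyldimethylsilyl)peroxy]-3,7-dimethyloct-1-en-4-ol | C=C[C@@H](C)[C@H](O)CC[C@](C)(CO[Si](C)(C)C(C)(C)C)OO[Si](C)(C)C(C)(C)C | intermediate
21 | (3R,4R,7R)-8-[(tert-butyldimethylsilyl)oxy]-7-[(tert-butyldimethylsilyl)peroxy]-3,7-dimethyloct-1-en-4-yl methanesulfonate | C=C[C@@H](C)[C@H](OS(C)(=O)=O)CC[C@](C)(CO[Si](C)(C)C(C)(C)C)OO[Si](C)(C)C(C)(C)C | intermediate
22 | tert-butyl({(3R,6S)-6-[(2R)-but-3-en-2-yl]-3-methyl-1,2-dioxan-3-yl}methoxy)dimethylsilane | C=C[C@@H](C)[C@@H]1CC[C@](C)(CO[Si](C)(C)C(C)(C)C)OO1 | intermediate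
23 | (2S)-2-[(3S,6R)-6-{[(tert-butyldimethylsilyl)oxy]methyl}-6-methyl-1,2-dioxan-3-yl]propanoic acid | OC(=O)[C@@H](C)[C@@H]1CC[C@](C)(CO[Si](C)(C)C(C)(C)C)OO1 | intermediate
24 | methyl (2S)-2-[(3S,6R)-6-(hydroxymethyl)-6-methyl-1,2-dioxan-3-yl]propanoate | COC(=O)[C@@H](C)[C@@H]1CC[C@](C)(CO)OO1 | intermediate
25 | methyl (2S)-2-[(3S,6R)-6-formyl-6-methyl-1,2-dioxan-3-yl]propanoate | COC(=O)[C@@H](C)[C@@H]1CC[C@](C)(C=O)OO1 | intermediate
26 | methyl (2S)-2-[(3S,6R)-6-methyl-6-{2-[(1R,4aR,8aR)-2,5,5,8a-tetramethyl-1,4,4a,5,6,7,8,8a-octahydronaphthalen-1-yl]ethenyl}-1,2-dioxan-3-yl]propanoate (E/Z mixture) | COC(=O)[C@@H](C)[C@@H]1CC[C@](C)(C=C[C@@H]2C(C)=CC[C@@H]3C(C)(C)CCC[C@@]23C)OO1 | intermediate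
27 | methyl (2S)-2-[(3S,6S)-6-methyl-6-{2-[(1R,4aR,8aR)-2,5,5,8a-tetramethyl-1,4,4a,5,6,7,8,8a-octahydronaphthalen-1-yl]ethyl}-1,2-dioxan-3-yl]propanoate | COC(=O)[C@@H](C)[C@@H]1CC[C@](C)(CC[C@@H]2C(C)=CC[C@@H]3C(C)(C)CCC[C@@]23C)OO1 | target

**Summary**

Total steps: 19. Longest linear sequence: 13 steps (steps 7 to 17, then 18 and 19).

Steps most likely to fail:

Step 2 (the proposed new method). The tertiary C4 radical may simply be reduced to the isopropyl group, or hydrogen atom transfer may go to the enone, before nickel couples the radical with C3. The fallback sets out from 2 and comes back at 6. Compound 2 is alkylated (LiN(iPr)2, THF, −78 °C) with ethyl 2-(bromomethyl)acrylate to ethyl 2-{[(1R,6R)-1,3-dimethyl-2-oxo-6-(prop-1-en-2-yl)cyclohex-3-en-1-yl]methyl}prop-2-enoate F1. Fe(acac)3/PhSiH3 (EtOH/ethylene glycol, 60 °C) then closes ring A by a hydrogen-atom-transfer-initiated 6-endo Giese cyclization onto the acrylate, giving ethyl (4aR,8aR)-4,4,7,8a-tetramethyl-8-oxo-1,2,3,4,4a,5,8,8a-octahydronaphthalene-2-carboxylate F2 (C2 epimers). LiOH gives (4aR,8aR)-4,4,7,8a-tetramethyl-8-oxo-1,2,3,4,4a,5,8,8a-octahydronaphthalene-2-carboxylic acid F3, N-hydroxypyridine-2-thione/DCC gives its 2-thioxopyridin-1(2H)-yl ester F4, and Barton decarboxylation (t-BuSH, hν) removes the helper carboxyl group to give 6.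

Step 9. Partial ionization at the tertiary carbon may erode the configuration at C13 during the intermolecular perhydrolysis. The fallback sets out from 15 and comes back at 22; it forms the tertiary C–O bond last and intramolecularly. Compound 15 is ozonized (O3; Me2S) through the ozonide (2S)-2-methyl-2-[2-(1,2,4-trioxolan-3-yl)ethyl]oxirane F5 to 3-[(2S)-2-methyloxiran-2-yl]propanal F6. The crotylboration of step 12 gives (3R,4R)-3-methyl-6-[(2S)-2-methyloxiran-2-yl]hex-1-en-4-ol F7, and MsCl/Et3N gives (3R,4R)-3-methyl-6-[(2S)-2-methyloxiran-2-yl]hex-1-en-4-yl methanesulfonate F8. CsOH·H2O/H2O2 in DMF displaces the mesylate with inversion to give (2S)-2-[(3S,4R)-3-hydroperoxy-4-methylhex-5-en-1-yl]-2-methyloxirane F9. Camphorsulfonic acid (cat.) then lets the hydroperoxide open the epoxide 6-exo at the tertiary carbon with inversion to {(3R,6S)-6-[(2R)-but-3-en-2-yl]-3-methyl-1,2-dioxan-3-yl}methanol F10, and TBSCl/imidazole gives 22.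

Step 18. The hindered sulfonyl carbanion may add poorly to the α-quaternary aldehyde, or the alkoxide adduct next to the peroxide-bearing carbon may fragment before the Smiles rearrangement. The fallback sets out from 9 and comes back at 26; it replaces the anionic olefination by a salt-free Wittig reaction that passes through an oxaphosphetane. Compound 9 is converted (I2, PPh3, imidazole) to (1R,4aR,8aR)-1-(iodomethyl)-2,5,5,8a-tetramethyl-1,4,4a,5,6,7,8,8a-octahydronaphthalene F11. Heating with PPh3 in MeCN gives {[(1R,4aR,8aR)-2,5,5,8a-tetramethyl-1,4,4a,5,6,7,8,8a-octahydronaphthalen-1-yl]methyl}triphenylphosphonium iodide F12. Its ylide (NaN(SiMe3)2, THF, −78 °C) reacts with 25 to give 26.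

**Further compounds**

F1 | step 2 | ethyl 2-{[(1R,6R)-1,3-dimethyl-2-oxo-6-(prop-1-en-2-yl)cyclohex-3-en-1-yl]methyl}prop-2-enoate | O=C1C(C)=CC[C@H](C(C)=C)[C@@]1(C)CC(=C)C(=O)OCC
F2 | step 2 | ethyl (4aR,8aR)-4,4,7,8a-tetramethyl-8-oxo-1,2,3,4,4a,5,8,8a-octahydronaphthalene-2-carboxylate | O=C1C(C)=CC[C@@H]2C(C)(C)CC(C(=O)OCC)C[C@@]12C
F3 | step 2 | (4aR,8aR)-4,4,7,8a-tetramethyl-8-oxo-1,2,3,4,4a,5,8,8a-octahydronaphthalene-2-carboxylic acid | O=C1C(C)=CC[C@@H]2C(C)(C)CC(C(O)=O)C[C@@]12C
F4 | step 2 | 2-thioxopyridin-1(2H)-yl (4aR,8aR)-4,4,7,8a-tetramethyl-8-oxo-1,2,3,4,4a,5,8,8a-octahydronaphthalene-2-carboxylate | O=C1C(C)=CC[C@@H]2C(C)(C)CC(C(=O)ON3C=CC=CC3=S)C[C@@]12C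
F5 | step 9 | (2S)-2-methyl-2-[2-(1,2,4-trioxolan-3-yl)ethyl]oxirane | O1OC(CC[C@@]2(C)CO2)OC1
F6 | step 9 | 3-[(2S)-2-methyloxiran-2-yl]propanal | O=CCC[C@@]1(C)CO1
F7 | step 9 | (3R,4R)-3-methyl-6-[(2S)-2-methyloxiran-2-yl]hex-1-en-4-ol | C=C[C@@H](C)[C@H](O)CC[C@@]1(C)CO1
F8 | step 9 | (3R,4R)-3-methyl-6-[(2S)-2-methyloxiran-2-yl]hex-1-en-4-yl methanesulfonate | C=C[C@@H](C)[C@H](OS(C)(=O)=O)CC[C@@]1(C)CO1
F9 | step 9 | (2S)-2-[(3S,4R)-3-hydroperoxy-4-methylhex-5-en-1-yl]-2-methyloxirane | C=C[C@@H](C)[C@@H](OO)CC[C@@]1(C)CO1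
F10 | step 9 | {(3R,6S)-6-[(2R)-but-3-en-2-yl]-3-methyl-1,2-dioxan-3-yl}methanol | C=C[C@@H](C)[C@@H]1CC[C@](C)(CO)OO1
F11 | step 18 | (1R,4aR,8aR)-1-(iodomethyl)-2,5,5,8a-tetramethyl-1,4,4a,5,6,7,8,8a-octahydronaphthalene | IC[C@@H]1C(C)=CC[C@@H]2C(C)(C)CCC[C@@]12C
F12 | step 18 | {[(1R,4aR,8aR)-2,5,5,8a-tetramethyl-1,4,4a,5,6,7,8,8a-octahydronaphthalen-1-yl]methyl}triphenylphosphonium iodide | [I-].C([P+](c1ccccc1)(c1ccccc1)c1ccccc1)[C@@H]1C(C)=CC[C@@H]2C(C)(C)CCC[C@@]12C
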